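**Time-free ratio.** The rate of target divided by the rate of homo product contains no clock, and the share asked for below is built from that ratio.

| flask | starting material | partner | protic impurity | temperature | remark | time |
|---|---|---|---|---|---|---|
| autumn | 0.32 M | 0.378 M | 0.072 M | 62 °C | run made earlier |  |
| spring | 0.53 M | 0.378 M | 0.072 M | 90 °C | run made earlier |  |
| midnight | 0.36 M | 0.378 M | 0.13 M | 62 °C | run made earlier |  |
| Sunday's | 0.36 M | 0.100 M | 0.0720 M | 90 °C |  | 30 h |
| Tuesday's | 0.36 M | 0.600 M | 0.200 M | 100 °C |  | 30 h |
| Wednesday's | 0.80 M | 0.378 M | 0.0720 M | 90 °C |  | 30 h |
| Saturday's | 0.36 M | 0.378 M | 0.0720 M | 70 °C |  | 30 h |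
| Monday's | 0.50 M | 0.200 M | 0.0720 M | 50 °C |  | 30 h |

| run | time / h | target / % | homo product / % |
|---|---|---|---|
| autumn | 0.833 | 0 | 0 |
| autumn | 2.50 | 2 | 0 |
| autumn | 4.00 | 0 | 0 |
| autumn | 6.00 | 1 | 0 |
| autumn | 10.0 | 3 | 1 |
| autumn | 12.0 | 0 | 0 |
| autumn | 15.0 | 7 | 0 |
| spring | 0.333 | 1 | 2 |
| spring | 1.00 | 7 | 1 |
| spring | 1.33 | 12 | 4 |
| spring | 2.00 | 19 | 5 |
| spring | 4.00 | 31 | 12 |
| spring | 6.00 | 43 | 19 |
| midnight | 3.00 | 0 | 1 |
| midnight | 6.00 | 3 | 1 |
| midnight | 10.0 | 1 | 0 |
| midnight | 12.0 | 1 | 0 |
| midnight | 15.0 | 6 | 0 |

(scatter of a reading: 2 percentage points)

- percentages count the starting material that a species holds: one homo product counts as two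
- steps under discussion: 2 open intermediate -> homo product; partner -> second intermediate; starting material <-> open intermediate; open intermediate + second intermediate -> target; partner + protic impurity -> quenched reagent; partner -> decomposed reagent

* ranking by share of target in all that became target or homo product, from high to low, at 30 h (Sunday's / Tuesday's / Wednesday's / Saturday's / Monday's)
* the same order at 10 d (Sunday's / Tuesday's / Wednesday's / Saturday's / Monday's)
* the share of target in all that became target or homo product of the flask you put first, at 30 h
* the share of target in all that became target or homo product of the flask you put last, at 30 h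

**Reading it.** Target takes one open intermediate and one second intermediate, which comes from partner, while homo product takes two open intermediates. The rate ratio should therefore run as c(partner) left over c(starting material) left, with the unreacted material standing in for the open intermediate. The spring run is the one with countable homo product. Its last reading gives 43% target against 19% homo product at a charge ratio of 0.713, so 3.17 is the selectivity factor σ, the rate ratio per unit of c(partner)/c(starting material). It is a reading with the scatter of 2 percentage points. This reckoning holds it across temperatures and leaves partner's side losses uncounted.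

**What slows it.** Write b for the charged c(partner)/c(starting material). The rate ratio starts at σb: 0.278 times σ gives 0.881 in Sunday's, and 1.67 times σ gives 5.29 in Tuesday's. Each target removes one partner from the numerator, and each product removes starting material from the denominator. Integrating the ratio gives a dividing value, 0.685.

Below it, the reckoning has partner reach zero while starting material remains, homo product take the rest, and the final share equal b. For Sunday's, with b below that value, it gives 27.8%. Above it, the reckoning has starting material consumed with a remainder w of partner per starting material charged, and the final share equals b minus w. For Tuesday's it gives w of 0.770, for a share of 89.7%. For Saturday's, with b of 1.05, it gives w of 0.225, for a lower end value of 82.5%. The spring run turned 62.0% into the two products by 6.00 h, so this reckoning takes the hot flasks as near their end values at 30 h. The share rises with b, so it puts Tuesday's first and Sunday's last.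

**The forecast.** It ranks Saturday's > Tuesday's > Monday's > Wednesday's > Sunday's at 30 h and Tuesday's > Saturday's > Monday's > Wednesday's > Sunday's at 10 d, with top 83% (72% to 93%) and low 18% (8% to 32%). Its ground is that “high starting material and scarce partner hurt the share”. The reckoning above differs on the first flask and on both numbers.

**The flasks.** At 30 h the order is Tuesday's > Saturday's > Monday's > Wednesday's > Sunday's, and at 10 d it is Tuesday's > Saturday's > Monday's > Wednesday's > Sunday's, with top 91.5% and low 28.3%.

    2 open intermediate → homo product (k = 0.104 M⁻¹ h⁻¹, Ea = 78.0 kJ mol⁻¹)
    partner → second intermediate (k = 0.611 h⁻¹, Ea = 117 kJ mol⁻¹)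
    starting material ⇌ open intermediate (K = 17.0, k = 0.0405 h⁻¹, Ea = 110 kJ mol⁻¹, ΔH = −76.0 kJ mol⁻¹)
    open intermediate + second intermediate → target (k = 0.309 M⁻¹ h⁻¹, Ea = 83.0 kJ mol⁻¹)
    partner + protic impurity → quenched reagent (k = 1.72 M⁻¹ h⁻¹, Ea = 77.0 kJ mol⁻¹)
    partner → decomposed reagent (k = 0.0262 h⁻¹, Ea = 103 kJ mol⁻¹)
    (constants at 70 °C)

**Partner short.** Sunday's holds 0% of its partner at 30.0 h, which makes partner the limiting reagent. The same run with the running short of partner taken away gives a share of 97.6% against 28.3% in Sunday's as it is, so the shortage is the main reason. The neighbour of Sunday's charged with 0.40 M of partner has b of 1.11, above the dividing value, so the reckoning with σ gives w of 0.274 and a share of 83.6%. Computed at 30.0 h, that neighbour's share is 83.3%.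

All runs come from a simulation for substances that don't exist, noise included.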